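**Strategy**

The 2,3-dihydro-4H-pyran-4-one ring (O1, stereocentre C2, methylene C3, ketone C4, enol ether C5=C6) is cut at C2–C3 and C5–C6. This exposes C3–C4–C5 as acetone whose two α-carbons are both nucleophilic, flanked by an aldehyde (C2, O1) and an acetyl unit (C6, methyl). The key step joins the three components in one flask: 2-methoxypropene adds to (Z)-icos-11-enal in a Ti-catalysed enantioselective ene reaction (C2–C3, sets C2), the enol ether that survives is C-acylated by trimethyl orthoacetate (C5–C6), and acid closes O1–C6. The precursor is an acyclic, achiral C20 aldehyde.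

Key step: step 2

Assumption: the Ti ligand built on (S)-2-amino-2'-hydroxy-1,1'-binaphthyl is taken as the antipode that leaves the Si face of the aldehyde open; if the sense proves opposite, the (R)-ligand is used with no other change.

**Route**

Step 1
Reactants: 1 (Z)-icos-11-en-1-ol
Product: 2 (Z)-icos-11-enal
Conditions: TEMPO (10 mol %), PhI(OAc)2 (1.1 equiv), CH2Cl2, rt
Reagents that add atoms: none
Why: TEMPO-catalysed oxidation (oxoammonium ion as active oxidant, PhI(OAc)2 as terminal oxidant) should take the primary alcohol to the aldehyde without over-oxidation under anhydrous conditions and leave the isolated Z-alkene untouched; no stereocentre is formed.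

Step 2
Reactants: 2 (Z)-icos-11-enal; 3 2-methoxypropene; 4 trimethyl orthoacetate
Product: 7 (R)-6-methyl-2-[(Z)-nonadec-10-en-1-yl]-2,3-dihydro-4H-pyran-4-one, via hydroxy enol ether 5 (not isolated), via hydroxy bis-ketal 6 (not isolated)
Conditions: a) preformed catalyst from Ti(OiPr)4, the Schiff base of (S)-2-amino-2'-hydroxy-1,1'-binaphthyl with 3-bromo-5-tert-butylsalicylaldehyde, and 3,5-di-tert-butylsalicylic acid (5 mol %), 2,6-di-tert-butyl-4-methylpyridine (10 mol %), 2-methoxypropene as solvent, 0 °C to rt, then volatiles removed; b) MeC(OMe)3 (1.5 equiv), BF3·OEt2 (30 mol %), CH2Cl2, −78 to −20 °C; c) 1 M aq HCl, THF, 0 °C to rt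
Reagents that add atoms: 2-methoxypropene COC(C)=C; trimethyl orthoacetate CC(OC)(OC)OC; water O
Why: The chiral Ti Lewis acid activates aldehyde 2 and 2-methoxypropene adds through its CH2 terminus in a carbonyl-ene (Mukaiyama-type) addition that forms C2–C3 and regenerates a terminal enol ether in 5; BF3 then ionises the orthoacetate to MeC(OMe)2+, which this enol ether attacks through C5 to form C5–C6, and methoxide return gives bis-ketal 6. Each stage is a known reaction type on its substrate class (Ti-catalysed asymmetric ene addition of 2-methoxypropene to aldehydes, Lewis-acid addition of orthoesters to enol ethers, acid cyclodehydration of δ-hydroxy-β-diketones, the last two being the logic of a Maitland–Japp annulation) and they are telescoped here. The pyranone ring closes at O1–C6 by 6-exo-trig attack of the C2 hydroxyl on the unmasked C6 carbonyl, or by 6-endo attack of the enol ether on the tethered dialkoxycarbenium ion if the hydroxyl exchanges onto the orthoester first, and both paths should end in 7 after loss of methanol. The only stereocentre, C2, is set in the ene stage by the chiral ligand on Ti, which leaves the Si face of the aldehyde open, and no later stage breaks a bond at C2. Regioselectivity (C5 and not C3 must be acylated) is secured by the substrate, because the ene stage leaves its only enol ether double bond at C4=C5, and the hindered pyridine keeps Brønsted acid from protonating it. Chemoselectivity over the remote Z-alkene follows from the far lower nucleophilicity of a 1,2-dialkyl olefin towards the dialkoxycarbenium ion.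

**Compound list**

1 | (Z)-icos-11-en-1-ol | CCCCCCCC/C=C\CCCCCCCCCCO | starting material
2 | (Z)-icos-11-enal | CCCCCCCC/C=C\CCCCCCCCCC=O | intermediate
3 | 2-methoxypropene | COC(C)=C | starting material
4 | trimethyl orthoacetate | CC(OC)(OC)OC | starting material
5 | (4R,14Z)-2-methoxytricosa-1,14-dien-4-ol | CCCCCCCC/C=C\CCCCCCCCC[C@@H](O)CC(OC)=C | intermediate
6 | (6R,16Z)-2,2,4,4-tetramethoxypentacos-16-en-6-ol | CCCCCCCC/C=C\CCCCCCCCC[C@@H](O)CC(OC)(OC)CC(C)(OC)OC | intermediate
7 | (R)-6-methyl-2-[(Z)-nonadec-10-en-1-yl]-2,3-dihydro-4H-pyran-4-one | CCCCCCCC/C=C\CCCCCCCCC[C@@H]1CC(=O)C=C(C)O1 | target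

**Step count and risks**

Total step count: 2. Longest linear sequence: 2 steps.

The route has only two steps, so both are ranked here.

1. Step 2 (key step). What may go wrong: erosion of facial selectivity in the ene stage with a flexible unbranched aldehyde; protonolysis or intermolecular ketalisation of the enol ether before it is C-acylated; a second orthoester addition. Fallback: setting out from 2, the ring is built by a different disconnection (C2–C3 and O1–C6). Aldehyde 2 undergoes an enantioselective hetero-Diels–Alder reaction with (E)-4-methoxy-2-(trimethylsilyloxy)penta-1,3-diene F1 (made beforehand from commercial 4-methoxypent-3-en-2-one with TMSOTf and Et3N). The catalyst is the chiral (salen)Cr(BF4) complex of trivalent chromium (salen = N,N'-bis(3,5-di-tert-butylsalicylidene)-trans-cyclohexane-1,2-diamine, antipode chosen for Si-face addition; 4 Å molecular sieves, tert-butyl methyl ether, −30 °C). This should give the cycloadduct (6R)-2-methoxy-2-methyl-6-[(Z)-nonadec-10-en-1-yl]-4-(trimethylsilyloxy)-5,6-dihydro-2H-pyran F2. TFA in CH2Cl2 at 0 °C then removes methanol and the silyl group, and the sequence comes back to the route at 7.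

2. Step 1. What may go wrong: over-oxidation, air oxidation and self-aldol condensation of the unbranched aldehyde during isolation and storage. Fallback: setting out from 1, the alcohol is oxidised fully (TEMPO, PhI(OAc)2, MeCN/H2O) to (Z)-icos-11-enoic acid F3. The acid is converted (carbonyldiimidazole, MeNH(OMe)·HCl, CH2Cl2) into (Z)-N-methoxy-N-methylicos-11-enamide F4. This stable amide is reduced with i-Bu2AlH (THF, −78 °C) just before use, and the sequence comes back to the route at 2.

**Further compounds**

F1 | step 2 | (E)-4-methoxy-2-(trimethylsilyloxy)penta-1,3-diene | C=C(O[Si](C)(C)C)/C=C(/OC)C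
F2 | step 2 | (6R)-2-methoxy-2-methyl-6-[(Z)-nonadec-10-en-1-yl]-4-(trimethylsilyloxy)-5,6-dihydro-2H-pyran | CCCCCCCC/C=C\CCCCCCCCC[C@@H]1CC(O[Si](C)(C)C)=CC(C)(OC)O1
F3 | step 1 | (Z)-icos-11-enoic acid | CCCCCCCC/C=C\CCCCCCCCCC(=O)O
F4 | step 1 | (Z)-N-methoxy-N-methylicos-11-enamide | CCCCCCCC/C=C\CCCCCCCCCC(=O)N(C)OC
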